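**Plan**

- Retrosynthesis: after removal of thirteen benzyl ethers and a blocking bromine, two bonds are cut together, C4(upper)–C6(lower) and C2–C3 of the upper ring C. This leads to the (Z)-enol gallate 8 and the C8-brominated lower unit 12. Compound 8 is cut further at the enol ester C–O bond (alkyne 6 + acid 7) and at the acetal carbon (phenol aldehyde 2 + aldehyde 3).
- Forward order: ring A aldehyde 2 → O1–C2 acyloxy acetal 5 → alkyne 6 → (Z)-enol gallate 8; lower unit 12 from (−)-epicatechin in three steps. Step 8 closes ring C by a Prins C2–C3 bond formation and joins the two flavan units in the same flask; step 9 unmasks all phenols.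
- Enabling feature: C2 lies between the ring oxygen O1 and the para-oxygenated ring B, so an oxocarbenium ion forms there easily. C3 is the β-carbon of a styrene whose α-carbon C4 is benzylic to the 5,7-dioxygenated ring A, so the C2–C3 closure leaves a stabilised flavan-4-yl cation at C4, which C6 of the lower ring A captures.
- Stereochemistry: the lower unit comes from (−)-epicatechin. In the upper unit, 2,3-cis follows from the Z enol ester in a chair-like closure, 3,4-trans from participation of the C3 gallate, and the absolute sense of C2/C3 from a chiral counter-anion.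

Key step: step 8

Remark: 5, 6 and 8 are racemic at the acetal carbon (the later C2), which becomes planar in step 8, so their SMILES leave it undefined. Which antipode of the step 8 acid gives the 2R,3R series is to be fixed by a trial with each; because 12 is enantiopure, any product of the wrong facial sense is a diastereomer of 15 and separable by chromatography.

**Step 1**
Reactants: 1 3,5-bis(benzyloxy)phenol
Product: 2 2-hydroxy-4,6-bis(benzyloxy)benzaldehyde
Conditions: MgCl2, Et3N, (CH2O)n, MeCN, reflux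
Reagents that add atoms: paraformaldehyde (formaldehyde) C=O
Why: Magnesium phenoxide-directed ortho-formylation (Casnati–Skattebøl) should place the formyl group only next to the free hydroxyl, and the two ortho positions of 1 are equivalent.

**Step 2**
Reactants: 2 2-hydroxy-4,6-bis(benzyloxy)benzaldehyde; 3 4-(benzyloxy)benzaldehyde
Product: 5 [4-(benzyloxy)phenyl][3,5-bis(benzyloxy)-2-formylphenoxy]methyl pivalate, via chloro ester 4 (not isolated)
Conditions: 3, PivCl, ZnCl2 (2 mol %), CH2Cl2, 0 °C → rt; then 2, NaH, THF/DMF, 0 °C → rt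
Reagents that add atoms: pivaloyl chloride CC(C)(C)C(Cl)=O
Why: ZnCl2-catalysed addition of the acyl chloride to the aldehyde should give α-chloroalkyl ester 4, which alkylates the sodium phenoxide of 2 at the benzylic carbon (acyloxyalkyl ether formation, as with chloromethyl pivalate); this installs the O1–C2 bond with pivalate as the group that leaves in step 8.

**Step 3**
Reactants: 5 [4-(benzyloxy)phenyl][3,5-bis(benzyloxy)-2-formylphenoxy]methyl pivalate
Product: 6 [4-(benzyloxy)phenyl][3,5-bis(benzyloxy)-2-ethynylphenoxy]methyl pivalate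
Conditions: TMSCHN2, n-BuLi, THF, −78 → 0 °C
Reagents that add atoms: trimethylsilyldiazomethane C[Si](C)(C)C=[N+]=[N-]
Why: Colvin homologation: the lithiated diazo reagent adds to the aldehyde, Peterson elimination and loss of N2 give an alkylidene carbene whose 1,2-hydrogen shift gives the terminal alkyne, and the hindered pivalate should not be attacked at low temperature.

**Step 4**
Reactants: 6 [4-(benzyloxy)phenyl][3,5-bis(benzyloxy)-2-ethynylphenoxy]methyl pivalate; 7 3,4,5-tris(benzyloxy)benzoic acid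
Product: 8 (Z)-2-{2-[[4-(benzyloxy)phenyl](pivaloyloxy)methoxy]-4,6-bis(benzyloxy)phenyl}ethenyl 3,4,5-tris(benzyloxy)benzoate
Conditions: [RuCl2(p-cymene)]2 (2 mol %), P(4-ClC6H4)3, DMAP (cat.), toluene, 60 °C
Reagents that add atoms: none
Why: Ruthenium-catalysed anti-Markovnikov addition of a carboxylic acid to a terminal alkyne through a vinylidene complex should give the (Z)-enol ester, fixing the alkene geometry that later becomes the 2,3-cis relationship.

**Step 5**
Reactants: 9 (−)-epicatechin
Product: 10 5,7,3',4'-tetra-O-benzyl-(−)-epicatechin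
Conditions: BnBr, K2CO3, DMF, 0 °C → rt
Reagents that add atoms: benzyl bromide BrCc1ccccc1
Why: Williamson etherification in which carbonate deprotonates only the four phenols, so the C3 alcohol stays free and C2 and C3 keep their configuration.

**Step 6**
Reactants: 10 5,7,3',4'-tetra-O-benzyl-(−)-epicatechin
Product: 11 8-bromo-5,7,3',4'-tetra-O-benzyl-(−)-epicatechin
Conditions: NBS, CH2Cl2, −78 °C → rt
Reagents that add atoms: N-bromosuccinimide O=C1CCC(=O)N1Br
Why: Electrophilic aromatic bromination should go to C8, the more reactive position of the most electron-rich ring A, which blocks C8 and leaves C6 as the only open nucleophilic site.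

**Step 7**
Reactants: 11 8-bromo-5,7,3',4'-tetra-O-benzyl-(−)-epicatechin; 7 3,4,5-tris(benzyloxy)benzoic acid
Product: 12 8-bromo-5,7,3',4'-tetra-O-benzyl-(−)-epicatechin 3-O-[3,4,5-tris(benzyloxy)benzoate]
Conditions: DCC, DMAP, CH2Cl2, rt
Reagents that add atoms: none
Why: Steglich esterification acylates the C3 alcohol with retention, since no bond to C3 is broken.

**Step 8**
Reactants: 8 (Z)-enol gallate acetal; 12 8-bromo lower unit gallate
Product: 15 5,7,4'-tri-O-benzyl-3-O-[3,4,5-tris(benzyloxy)benzoyl]-(−)-epiafzelechin-(4β→6)-8-bromo-5,7,3',4'-tetra-O-benzyl-(−)-epicatechin 3-O-[3,4,5-tris(benzyloxy)benzoate], via aryl oxocarbenium ion 13 (not isolated), via cis-fused dioxolan-2-ylium ion 14 (not isolated)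
Conditions: chiral IDPi acid (O2Ar*)P(=NTf)–N=P(NHTf)(O2Ar*), O2Ar* = 3,3'-bis[3,5-(CF3)2C6H3]-1,1'-binaphthalene-2,2'-diolate (5 mol %), 12 (3 equiv), 5 Å MS, CH2Cl2, −60 → −20 °C, slow addition of 8
Reagents that add atoms: none
Why: Proposed new method: the chiral acid ionises the acetal pivalate of 8 to aryl oxocarbenium ion 13 (O1=C2, stabilised by ring B), held as a contact ion pair with the confined chiral anion, and C3, the β-carbon of the ring A styrene, attacks C2 in a 6-endo-trig Prins closure of ring C; the closest known reaction types are the Brønsted-acid-catalysed asymmetric Prins cyclisation of aldehydes with homoallylic alcohols through chiral oxocarbenium ion pairs and the Lewis-acid Prins cyclisation of α-acyloxy ethers with Friedel–Crafts termination. The cation left at C4, benzylic to the 5,7-dioxygenated ring A, is caught by the gallate carbonyl oxygen in a five-membered acyloxonium closure to the cis-fused ion 14, a temporary ring that is opened again in the same flask. C2 and C3 are set together in a chair-like transition state with the C2 aryl group equatorial, where the Z geometry of the enol ester places the C3 oxygen axial (2,3-cis) and the chiral anion selects the face of 13 (2R,3R). C4 is set when C6 of 12 opens 14 anti to the participating oxygen, which gives the 3,4-trans (4β) interflavan bond and returns the proton to the catalyst. The step needs site selectivity at four places: pivalate leaves in preference to the aryloxide so that O1–C2 stays intact, the donor ring A makes C3 and not C4 the nucleophilic alkene carbon, the tethered alkene outruns external arenes for 13, and the C8 bromine leaves C6 as the only open site of the lower ring A, while the excess of 12 suppresses self-condensation through the upper ring A.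

**Step 9**
Reactants: 15 protected 8-bromo dimer
Product: 16 (−)-epiafzelechin 3-O-gallate-(4β→6)-(−)-epicatechin 3-O-gallate (upper unit 2R,3R,4S; lower unit 2R,3R)
Conditions: H2 (1 atm), Pd(OH)2/C, THF/MeOH/H2O, rt
Reagents that add atoms: none
Why: Hydrogenolysis over Pd(OH)2/C should cleave the thirteen benzyl ethers and the aryl C–Br bond in one operation, while the two gallate esters, the interflavan bond and all five stereocentres are not touched.

**Compound list**

1 | 3,5-bis(benzyloxy)phenol | Oc1cc(OCc2ccccc2)cc(OCc2ccccc2)c1 | starting material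
2 | 2-hydroxy-4,6-bis(benzyloxy)benzaldehyde | O=Cc1c(O)cc(OCc2ccccc2)cc1OCc1ccccc1 | intermediate
3 | 4-(benzyloxy)benzaldehyde | O=Cc1ccc(OCc2ccccc2)cc1 | starting material
4 | chloro[4-(benzyloxy)phenyl]methyl pivalate | CC(C)(C)C(=O)OC(Cl)c1ccc(OCc2ccccc2)cc1 | intermediate
5 | [4-(benzyloxy)phenyl][3,5-bis(benzyloxy)-2-formylphenoxy]methyl pivalate | CC(C)(C)C(=O)OC(Oc1cc(OCc2ccccc2)cc(OCc2ccccc2)c1C=O)c1ccc(OCc2ccccc2)cc1 | intermediate
6 | [4-(benzyloxy)phenyl][3,5-bis(benzyloxy)-2-ethynylphenoxy]methyl pivalate | CC(C)(C)C(=O)OC(Oc1cc(OCc2ccccc2)cc(OCc2ccccc2)c1C#C)c1ccc(OCc2ccccc2)cc1 | intermediate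
7 | 3,4,5-tris(benzyloxy)benzoic acid | OC(=O)c1cc(OCc2ccccc2)c(OCc2ccccc2)c(OCc2ccccc2)c1 | starting material
8 | (Z)-2-{2-[[4-(benzyloxy)phenyl](pivaloyloxy)methoxy]-4,6-bis(benzyloxy)phenyl}ethenyl 3,4,5-tris(benzyloxy)benzoate | CC(C)(C)C(=O)OC(Oc1cc(OCc2ccccc2)cc(OCc2ccccc2)c1/C=C\OC(=O)c1cc(OCc2ccccc2)c(OCc2ccccc2)c(OCc2ccccc2)c1)c1ccc(OCc2ccccc2)cc1 | intermediate
9 | (−)-epicatechin | O[C@@H]1Cc2c(O)cc(O)cc2O[C@@H]1c1ccc(O)c(O)c1 | starting material
10 | 5,7,3',4'-tetra-O-benzyl-(−)-epicatechin | O[C@@H]1Cc2c(OCc3ccccc3)cc(OCc3ccccc3)cc2O[C@@H]1c1ccc(OCc2ccccc2)c(OCc2ccccc2)c1 | intermediate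
11 | 8-bromo-5,7,3',4'-tetra-O-benzyl-(−)-epicatechin | O[C@@H]1Cc2c(OCc3ccccc3)cc(OCc3ccccc3)c(Br)c2O[C@@H]1c1ccc(OCc2ccccc2)c(OCc2ccccc2)c1 | intermediate
12 | 8-bromo-5,7,3',4'-tetra-O-benzyl-(−)-epicatechin 3-O-[3,4,5-tris(benzyloxy)benzoate] | O=C(O[C@@H]1Cc2c(OCc3ccccc3)cc(OCc3ccccc3)c(Br)c2O[C@@H]1c1ccc(OCc2ccccc2)c(OCc2ccccc2)c1)c1cc(OCc2ccccc2)c(OCc2ccccc2)c(OCc2ccccc2)c1 | intermediate
13 | aryl oxocarbenium ion from 8 (O1=C2 cation carrying the (Z)-enol gallate, ion pair with the catalyst anion) | O=C(O/C=C\c1c(OCc2ccccc2)cc(OCc2ccccc2)cc1[O+]=Cc1ccc(OCc2ccccc2)cc1)c1cc(OCc2ccccc2)c(OCc2ccccc2)c(OCc2ccccc2)c1 | intermediate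
14 | 2-[3,4,5-tris(benzyloxy)phenyl]-1,3-dioxolan-2-ylium ion cis-fused across C3–C4 of 5,7,4'-tri-O-benzyl-epiafzelechin (C2 aryl, O3 and O4 on the same face) | O1[C@@H]2[C@H]([O+]=C1c1cc(OCc3ccccc3)c(OCc3ccccc3)c(OCc3ccccc3)c1)c1c(OCc3ccccc3)cc(OCc3ccccc3)cc1O[C@@H]2c1ccc(OCc2ccccc2)cc1 | intermediate
15 | 5,7,4'-tri-O-benzyl-3-O-[3,4,5-tris(benzyloxy)benzoyl]-(−)-epiafzelechin-(4β→6)-8-bromo-5,7,3',4'-tetra-O-benzyl-(−)-epicatechin 3-O-[3,4,5-tris(benzyloxy)benzoate] | O=C(O[C@@H]1[C@@H](c2c(OCc3ccccc3)c(Br)c3c(c2OCc2ccccc2)C[C@@H](OC(=O)c2cc(OCc4ccccc4)c(OCc4ccccc4)c(OCc4ccccc4)c2)[C@@H](c2ccc(OCc4ccccc4)c(OCc4ccccc4)c2)O3)c2c(OCc3ccccc3)cc(OCc3ccccc3)cc2O[C@@H]1c1ccc(OCc2ccccc2)cc1)c1cc(OCc2ccccc2)c(OCc2ccccc2)c(OCc2ccccc2)c1 | intermediate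
16 | (−)-epiafzelechin 3-O-gallate-(4β→6)-(−)-epicatechin 3-O-gallate | O=C(O[C@@H]1[C@@H](c2c(O)cc3c(c2O)C[C@@H](OC(=O)c2cc(O)c(O)c(O)c2)[C@@H](c2ccc(O)c(O)c2)O3)c2c(O)cc(O)cc2O[C@@H]1c1ccc(O)cc1)c1cc(O)c(O)c(O)c1 | target

**Step count and risks**

Total steps: 9. Longest linear sequence: 6 (steps 1, 2, 3, 4, 8, 9).

Steps most likely to fail:

1. Step 8 (the step beyond known chemistry). The ion pair may not control which face of the oxocarbenium ion is attacked (poor facial selectivity). Ring closure may also lose out to intermolecular arylation of the oxocarbenium ion, to a five-membered closure through C4, or to self-condensation through the upper ring A. The fallback uses known chemistry, sets out from nucleophile 12 and acid 7, takes the upper unit from the chiral pool and returns at 15. Purchased (−)-epiafzelechin F1 would be benzylated at its three phenols (BnBr, K2CO3, DMF) to 5,7,4'-tri-O-benzyl-(−)-epiafzelechin F2. Oxidation at C4 with DDQ in the presence of 2-ethoxyethanol should give 4β-(2-ethoxyethoxy) ether F3, and Steglich esterification with 7 (DCC, DMAP) gallate F4. TMSOTf at −78 °C would ionise F4, and an excess of 12 should capture the cation at C6 anti to the participating gallate, which gives 15.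

2. Step 4. The acid may add in the Markovnikov sense or with erosion of the Z geometry, and it may exchange with the pivalate at the acetal carbon on heating. The fallback sets out from alkyne 6 and returns at 8. Rhodium-catalysed trans-hydroboration with pinacolborane ([Rh(cod)Cl]2, P(iPr)3, Et3N, cyclohexane) should give (Z)-alkenylboronate F5. Copper-promoted oxidative C–O coupling of the Chan–Lam type with acid 7 (Cu(OAc)2, Et3N, 4 Å MS, air) should then form the enol ester with retention of the alkene geometry.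

3. Step 3. The lithiated diazo reagent may attack the acyloxy acetal (loss of the pivalate, cleavage of the O1–C2 bond) instead of only the aldehyde. The fallback sets out from 2, builds the alkyne before the acetal, and returns at 6. Silylation (TIPSCl, imidazole, DMF) would give silyl ether F6, Colvin homologation aryl alkyne F7, and TBAF/AcOH 2-ethynylphenol F8. O-alkylation of F8 with chloro ester 4 (NaH, as in step 2) should then give 6.

**Further compounds**

F1 | step 8 | (−)-epiafzelechin | O[C@@H]1Cc2c(O)cc(O)cc2O[C@@H]1c1ccc(O)cc1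
F2 | step 8 | 5,7,4'-tri-O-benzyl-(−)-epiafzelechin | O[C@@H]1Cc2c(OCc3ccccc3)cc(OCc3ccccc3)cc2O[C@@H]1c1ccc(OCc2ccccc2)cc1
F3 | step 8 | 4β-(2-ethoxyethoxy)-5,7,4'-tri-O-benzyl-(−)-epiafzelechin | O[C@@H]1[C@@H](OCCOCC)c2c(OCc3ccccc3)cc(OCc3ccccc3)cc2O[C@@H]1c1ccc(OCc2ccccc2)cc1
F4 | step 8 | 4β-(2-ethoxyethoxy)-5,7,4'-tri-O-benzyl-(−)-epiafzelechin 3-O-[3,4,5-tris(benzyloxy)benzoate] | O=C(O[C@@H]1[C@@H](OCCOCC)c2c(OCc3ccccc3)cc(OCc3ccccc3)cc2O[C@@H]1c1ccc(OCc2ccccc2)cc1)c1cc(OCc2ccccc2)c(OCc2ccccc2)c(OCc2ccccc2)c1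
F5 | step 4 | [4-(benzyloxy)phenyl]{3,5-bis(benzyloxy)-2-[(Z)-2-(4,4,5,5-tetramethyl-1,3,2-dioxaborolan-2-yl)ethenyl]phenoxy}methyl pivalate | CC(C)(C)C(=O)OC(Oc1cc(OCc2ccccc2)cc(OCc2ccccc2)c1/C=C\B1OC(C)(C)C(C)(C)O1)c1ccc(OCc2ccccc2)cc1
F6 | step 3 | 2,4-bis(benzyloxy)-6-[(triisopropylsilyl)oxy]benzaldehyde | CC(C)[Si](Oc1cc(OCc2ccccc2)cc(OCc2ccccc2)c1C=O)(C(C)C)C(C)C
F7 | step 3 | [3,5-bis(benzyloxy)-2-ethynylphenoxy]triisopropylsilane | CC(C)[Si](Oc1cc(OCc2ccccc2)cc(OCc2ccccc2)c1C#C)(C(C)C)C(C)C
F8 | step 3 | 3,5-bis(benzyloxy)-2-ethynylphenol | Oc1cc(OCc2ccccc2)cc(OCc2ccccc2)c1C#C
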